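You set a neighbour flask with 8.0 mM of starting material beside this one with 2.0 mM, asked for a quick number on the smaller charge, and suspected the gas was the thing to watch. I began from that hunch.

starting material 2.0 mM; gas phase 0.85 mM (held); protic impurity 2.00 mM; time 40 s

    gas phase ⇌ dissolved gas, rate k1*(csat - [dissolved gas]) (k1 = 0.016 s⁻¹, csat = 0.85 mM)
    starting material + dissolved gas → target (k2 = 260 M⁻¹ s⁻¹)
    starting material → side product (k3 = 0.23 s⁻¹)
    dissolved gas → decomposed reagent (k4 = 0.014 s⁻¹)
    starting material + target ⇌ idle adduct, settled at all times (K5 = 970 M⁻¹)
    dissolved gas + protic impurity → quenched reagent (k6 = 10 M⁻¹ s⁻¹)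

- percent here means starting material units held: one idle adduct counts as two
- what is said of target includes idle adduct
- at the start none of the gas is dissolved
- in an amount of target, one idle adduct counts as one target
- run time (flask): 40 s

- target and idle adduct together at 40 s, in percent of the starting material charged
- concentration of dissolved gas in solution at 40 s, in percent of saturation

In this flask gas entered an empty solution at F = 0.0136 mM s⁻¹. Starting material caught dissolved gas at a rate constant C = 0.520 s⁻¹ at the charge, faster than the side step's d = 0.23 s⁻¹, but C fell as starting material decayed. I looked for the crossing where the two were equal, and added a tail for gas arriving later: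

t× = ln(C/d)/d = 3.55 s

t(h) = t× + 0.5/d = 5.72 s, the harvest time, the crossing plus half a lifetime of starting material

Y = F·t(h)/charge = 3.89 %

From the end of the harvest I let dissolved gas rise from nothing, with quenching taken as pseudo-first-order at the charged protic impurity. Transfer, decomposition and quenching together gave a relaxation constant L:

L = 0.0500 s⁻¹, plateau 32.0 % of saturation

sat = 26.2 %

The forecast said 3.3 % and 26 %, reasoning that “only around 0.07 mM of target forms”.

This flask gave 3.38 % and 26.2 %, so my yield stood 1.15 times the result. Target and idle adduct together already reached 3.26 % at 20.0 s, which is 3.50 harvest times.

For the neighbour flask, I reckoned the crossing at 9.57 s and the harvest time at 11.7 s, and the same reckoning gave 2.00 %. That flask gave 1.80 %.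

(All constants were chosen freely; the run is a simulation.)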